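The cyclohexene is assembled acyclically and closed last at the bond between C5 (the ring carbon carrying the benzoate) and C6 (the allylic carbinol next to C1), by a titanocene pinacol cyclisation of a (Z)-enal/α-alkoxy aldehyde. The 1,6-dialdehyde precursor carries the C3/C4 diol of D-threitol (D-tartrate pool) as a trans-acetonide and the C7 benzoate; its (Z)-trisubstituted alkene comes from a Morita–Baylis–Hillman adduct. The key step exploits the trans-fused dioxolane on C3/C4: it locks the forming half-chair so that the only geometry with both bulky titanium-bound oxygens anti (O5 axial, O6 pseudoaxial) is the target's 4,5-cis/5,6-trans array. Ring, C5 and C6 are set in one operation.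

Key step: step 9

Remark on numbering: C1 is the alkene carbon bearing the benzoyloxymethyl carbon C7, C2 the alkene CH, C3 and C4 the free carbinols, C5 the benzoate carbon, C6 the allylic carbinol; in this numbering the target is 3R,4S,5R,6S.
Assumption: (−)-2,3-O-isopropylidene-D-threitol (from D-tartaric acid) is commercially available; adduct 6 is carried as a mixture of carbinol epimers because that centre becomes sp2 in step 4.

Step 1
Reactants: 1 (−)-2,3-O-isopropylidene-D-threitol; 2 tert-butyldimethylsilyl chloride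
Product: 3 [(4R,5R)-5-{[(tert-butyldimethylsilyl)oxy]methyl}-2,2-dimethyl-1,3-dioxolan-4-yl]methanol
Conditions: NaH (1.0 equiv), THF, 0 °C; then TBSCl (1.0 equiv), 0 °C → rt
Reagents that add atoms: tert-butyldimethylsilyl chloride, CC(C)(C)[Si](C)(C)Cl
Why: O-silylation of the monosodium alkoxide of a C2-symmetric diol should stop at the mono-ether, the two hydroxyls being equivalent and no stereocentre being touched.

Step 2
Reactants: 3 mono-TBS ether
Product: 4 (4S,5R)-5-{[(tert-butyldimethylsilyl)oxy]methyl}-2,2-dimethyl-1,3-dioxolane-4-carbaldehyde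
Conditions: Dess–Martin periodinane, pyridine, CH2Cl2, 0 °C → rt
Reagents that add atoms: none
Why: Dess–Martin oxidation of the primary alcohol under buffered conditions should give the α-alkoxy aldehyde without epimerisation, the trans-dioxolane being the thermodynamic arrangement in any case.

Step 3
Reactants: 4 aldehyde; 5 methyl acrylate
Product: 6 methyl 2-{hydroxy[(4R,5R)-5-{[(tert-butyldimethylsilyl)oxy]methyl}-2,2-dimethyl-1,3-dioxolan-4-yl]methyl}prop-2-enoate (both carbinol epimers)
Conditions: DABCO (1.0 equiv), methyl acrylate (3 equiv), 1,4-dioxane/H2O (1:1), rt, 2–4 d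
Reagents that add atoms: methyl acrylate, C=CC(=O)OC
Why: Morita–Baylis–Hillman reaction of an activated α-alkoxy aldehyde, accelerated in aqueous dioxane, should install C1, C6 and C7 at once; the new carbinol centre need not be controlled.

Step 4
Reactants: 6 Baylis–Hillman adduct; 7 N-bromosuccinimide
Product: 8 methyl (Z)-2-(bromomethyl)-3-[(4R,5R)-5-{[(tert-butyldimethylsilyl)oxy]methyl}-2,2-dimethyl-1,3-dioxolan-4-yl]prop-2-enoate
Conditions: NBS (1.3 equiv), Me2S (1.5 equiv), CH2Cl2, 0 °C → rt
Reagents that add atoms: N-bromosuccinimide, O=C1CCC(=O)N1Br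
Why: Corey–Kim-type activation of the allylic alcohol followed by SN2′ attack of bromide should give the thermodynamically preferred (Z)-bromide with the ester trans and CH2Br cis to the dioxolane, which fixes C6 (CH2Br) cis and C7 (ester) trans to C3.

Step 5
Reactants: 8 bromo ester
Product: 9 (Z)-2-(bromomethyl)-3-[(4R,5R)-5-{[(tert-butyldimethylsilyl)oxy]methyl}-2,2-dimethyl-1,3-dioxolan-4-yl]prop-2-en-1-ol
Conditions: i-Bu2AlH (2.3 equiv), CH2Cl2, −78 °C; aq. potassium sodium tartrate
Reagents that add atoms: none
Why: 1,2-reduction of the enoate by the electrophilic hydride i-Bu2AlH at −78 °C should leave the allylic bromide and the alkene geometry intact.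

Step 6
Reactants: 9 bromo alcohol; 10 benzoyl chloride
Product: 11 (Z)-2-(bromomethyl)-3-[(4R,5R)-5-{[(tert-butyldimethylsilyl)oxy]methyl}-2,2-dimethyl-1,3-dioxolan-4-yl]prop-2-en-1-yl benzoate
Conditions: BzCl (1.2 equiv), i-Pr2NEt, DMAP (5 mol %), CH2Cl2, 0 °C
Reagents that add atoms: benzoyl chloride, O=C(Cl)c1ccccc1
Why: DMAP-catalysed acylation of the only free hydroxyl places the C7 benzoate, the hindered base avoiding quaternisation by the allylic bromide.

Step 7
Reactants: 11 silyl ether
Product: 12 (Z)-2-(bromomethyl)-3-[(4R,5R)-5-(hydroxymethyl)-2,2-dimethyl-1,3-dioxolan-4-yl]prop-2-en-1-yl benzoate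
Conditions: HF·pyridine, THF, 0 °C → rt
Reagents that add atoms: none
Why: Fluoride-mediated desilylation in an acidic, non-nucleophilic medium should free the C5 alcohol without benzoate migration, bromide displacement or acetonide loss.

Step 8
Reactants: 12 bromo alcohol; 13 N-methylmorpholine N-oxide
Product: 15 (Z)-2-formyl-3-[(4R,5S)-5-formyl-2,2-dimethyl-1,3-dioxolan-4-yl]prop-2-en-1-yl benzoate, via bromo aldehyde 14 (not isolated)
Conditions: Pr4N[RuO4] (5 mol %), NMO (5 equiv), 4 Å molecular sieves, MeCN/CH2Cl2, 0 °C → rt; short silica plug, used at once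
Reagents that add atoms: N-methylmorpholine N-oxide, C[N+]1([O-])CCOCC1
Why: Ley–Griffith oxidation of the primary alcohol and Kornblum-type oxidation of the allylic bromide (SN2 O-alkylation of the N-oxide, then loss of N-methylmorpholine) should run in one pot, neither touching the alkene, so the C6 formyl group stays cis to C3.

Step 9
Reactants: 15 dialdehyde
Product: 16 [(3R,4R,5R,6S)-5,6-dihydroxy-3,4-(isopropylidenedioxy)cyclohex-1-en-1-yl]methyl benzoate
Conditions: Cp2TiPh (2.5 equiv; made at −78 °C from Cp2TiCl2, i-PrMgCl, then PhMgBr), THF, slow addition of 15 (high dilution), −78 → −20 °C; then aq. NH4Cl, air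
Reagents that add atoms: none
Why: Cp2TiPh (monomeric, trivalent titanium) transfers one electron to each formyl group, and the two titanium-bound ketyl carbons join to form the C5–C6 bond, the enal-derived ketyl reacting at C6 because only that closes a six-membered ring; aqueous work-up frees the diol. The reaction type is the intramolecular pinacol coupling of a 1,6-dialdehyde with a bulky titanocene reagent, a known trans-selective route to cyclohexane-1,2-diols. The carbocycle closes in a 6-exo-trig sense at both carbonyl carbons, both oxygens ending outside the ring. C5 is controlled by C4: the trans-fused dioxolane holds O3 and O4 equatorial, so the C4–O bond lies anti to the forming bond (Felkin–Anh), which places O5 axial and cis to O4. C6 is controlled by C5: the two Cp2(Ph)Ti–O groups cannot chelate and avoid each other, and in the locked half-chair an anti arrangement exists only with O6 pseudoaxial and trans to O5, which also relieves A(1,2) strain with the CH2OBz group on C1. The step needs trans and facial diastereoselectivity, six-ring closure in preference to intermolecular or C2 coupling and to β-alkoxide loss, and an intact (Z)-alkene; these should be secured by the acetonide lock, the cis disposition of the two formyl-bearing arms, high dilution at low temperature and the single-electron character of the reagent.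

Step 10
Reactants: 16 diol; 10 benzoyl chloride
Product: 17 [(3R,4S,5R,6S)-5-(benzoyloxy)-6-hydroxy-3,4-(isopropylidenedioxy)cyclohex-1-en-1-yl]methyl benzoate
Conditions: BzCl (1.05 equiv), pyridine, CH2Cl2, −40 → 0 °C
Reagents that add atoms: benzoyl chloride, O=C(Cl)c1ccccc1
Why: Kinetic mono-acylation should favour the axial C5 hydroxyl, which is activated by hydrogen bonding to the cis O4, over the C6 hydroxyl, which is shielded by the CH2OBz group on C1 and hydrogen-bonded to the C7 ester; the locked trans-diaxial relationship also precludes acyl migration.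

Step 11
Reactants: 17 acetonide dibenzoate
Product: 18 [(3R,4S,5R,6S)-5-(benzoyloxy)-3,4,6-trihydroxycyclohex-1-en-1-yl]methyl benzoate (CNP0198957.1)
Conditions: AcOH/H2O (4:1), 40 °C
Reagents that add atoms: none
Why: Acid hydrolysis of the strained trans-fused isopropylidene acetal should free O3 and O4 under conditions in which benzoates neither cleave nor migrate and no stereocentre is affected.

Compound list
1 | (−)-2,3-O-isopropylidene-D-threitol, (4R,5R)-2,2-dimethyl-1,3-dioxolane-4,5-dimethanol | OC[C@H]1OC(C)(C)O[C@@H]1CO | starting material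
2 | tert-butyldimethylsilyl chloride | CC(C)(C)[Si](C)(C)Cl | starting material
3 | [(4R,5R)-5-{[(tert-butyldimethylsilyl)oxy]methyl}-2,2-dimethyl-1,3-dioxolan-4-yl]methanol | OC[C@H]1OC(C)(C)O[C@@H]1CO[Si](C)(C)C(C)(C)C | intermediate
4 | (4S,5R)-5-{[(tert-butyldimethylsilyl)oxy]methyl}-2,2-dimethyl-1,3-dioxolane-4-carbaldehyde | O=C[C@H]1OC(C)(C)O[C@@H]1CO[Si](C)(C)C(C)(C)C | intermediate
5 | methyl acrylate | C=CC(=O)OC | starting material
6 | methyl 2-{hydroxy[(4R,5R)-5-{[(tert-butyldimethylsilyl)oxy]methyl}-2,2-dimethyl-1,3-dioxolan-4-yl]methyl}prop-2-enoate, both carbinol epimers | C=C(C(=O)OC)C(O)[C@H]1OC(C)(C)O[C@@H]1CO[Si](C)(C)C(C)(C)C | intermediate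
7 | N-bromosuccinimide | O=C1CCC(=O)N1Br | starting material
8 | methyl (Z)-2-(bromomethyl)-3-[(4R,5R)-5-{[(tert-butyldimethylsilyl)oxy]methyl}-2,2-dimethyl-1,3-dioxolan-4-yl]prop-2-enoate | COC(=O)/C(CBr)=C/[C@H]1OC(C)(C)O[C@@H]1CO[Si](C)(C)C(C)(C)C | intermediate
9 | (Z)-2-(bromomethyl)-3-[(4R,5R)-5-{[(tert-butyldimethylsilyl)oxy]methyl}-2,2-dimethyl-1,3-dioxolan-4-yl]prop-2-en-1-ol | OC/C(CBr)=C/[C@H]1OC(C)(C)O[C@@H]1CO[Si](C)(C)C(C)(C)C | intermediate
10 | benzoyl chloride | O=C(Cl)c1ccccc1 | starting material
11 | (Z)-2-(bromomethyl)-3-[(4R,5R)-5-{[(tert-butyldimethylsilyl)oxy]methyl}-2,2-dimethyl-1,3-dioxolan-4-yl]prop-2-en-1-yl benzoate | O=C(OC/C(CBr)=C/[C@H]1OC(C)(C)O[C@@H]1CO[Si](C)(C)C(C)(C)C)c1ccccc1 | intermediate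
12 | (Z)-2-(bromomethyl)-3-[(4R,5R)-5-(hydroxymethyl)-2,2-dimethyl-1,3-dioxolan-4-yl]prop-2-en-1-yl benzoate | O=C(OC/C(CBr)=C/[C@H]1OC(C)(C)O[C@@H]1CO)c1ccccc1 | intermediate
13 | N-methylmorpholine N-oxide | C[N+]1([O-])CCOCC1 | starting material
14 | (Z)-2-(bromomethyl)-3-[(4R,5S)-5-formyl-2,2-dimethyl-1,3-dioxolan-4-yl]prop-2-en-1-yl benzoate | O=C(OC/C(CBr)=C/[C@H]1OC(C)(C)O[C@@H]1C=O)c1ccccc1 | intermediate (not isolated)
15 | (Z)-2-formyl-3-[(4R,5S)-5-formyl-2,2-dimethyl-1,3-dioxolan-4-yl]prop-2-en-1-yl benzoate | O=C(OC/C(C=O)=C/[C@H]1OC(C)(C)O[C@@H]1C=O)c1ccccc1 | intermediate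
16 | [(3R,4R,5R,6S)-5,6-dihydroxy-3,4-(isopropylidenedioxy)cyclohex-1-en-1-yl]methyl benzoate | O=C(OCC1=C[C@H]2OC(C)(C)O[C@@H]2[C@H](O)[C@H]1O)c1ccccc1 | intermediate
17 | [(3R,4S,5R,6S)-5-(benzoyloxy)-6-hydroxy-3,4-(isopropylidenedioxy)cyclohex-1-en-1-yl]methyl benzoate | O=C(OCC1=C[C@H]2OC(C)(C)O[C@@H]2[C@H](OC(=O)c2ccccc2)[C@H]1O)c1ccccc1 | intermediate
18 | [(3R,4S,5R,6S)-5-(benzoyloxy)-3,4,6-trihydroxycyclohex-1-en-1-yl]methyl benzoate | O=C(OCC1=C[C@@H](O)[C@H](O)[C@H](OC(=O)c2ccccc2)[C@H]1O)c1ccccc1 | target

Total step count: 11. Longest linear sequence: 11 steps (1 → 18).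

Steps most likely to fail

Step 9 (key step). Diastereocontrol may be lost through a chelated or wrong-face transition state, the enal ketyl may be over-reduced with loss of the C3 oxygen, or the enal may isomerise before closure. Fallback: the same bond would be closed by an intramolecular Corey–Chaykovsky epoxidation. It sets out from alcohol 12, which Dess–Martin periodinane/pyridine oxidises to bromo aldehyde 14, isolated this time. Tetrahydrothiophene in acetone alkylates at C6 to give the allylic sulfonium bromide F1. K2CO3 in MeCN forms the ylide, which adds to the C5 aldehyde (Felkin–Anh, O5 cis to O4) and closes to the cis-fused 5,6-vinyl epoxide F2. Dilute aqueous H2SO4 in THF should then open F2 at the allylic C6 in the trans-diaxial sense, and the route is rejoined at diol 16.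

Step 10. Acylation may occur at the allylic O6 or at both hydroxyls. Fallback: O6 and O7 are tied together before O5 is acylated. Setting out from 16, K2CO3/MeOH removes the C7 benzoate to give the acetonide triol F3. 2,2-Dimethoxypropane with pyridinium p-toluenesulfonate closes the only possible second acetal, the six-membered 6,7-O-isopropylidene compound F4, since the trans-diaxial O5/O6 pair cannot bridge. BzCl/DMAP/pyridine esterifies the remaining O5 to give the bis-acetonide benzoate F5, and AcOH/H2O removes both acetals to give the 5-O-benzoyl tetraol F6. BzCl (1.0 equiv) with 2,4,6-collidine at −40 °C should then acylate only the primary allylic hydroxyl, and the route is rejoined at target 18.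

Step 8. The (Z)-enal may isomerise through amine-mediated conjugate addition, or the N-oxide displacement may go by SN2′ attack or elimination. Fallback: C6 is taken to the alcohol level first. Setting out from 12, caesium levulinate in DMF displaces the bromide by SN2 to give the levulinate F7. Hydrazine acetate in CH2Cl2/MeOH removes the levulinoyl group selectively to give the diol F8. Dess–Martin periodinane/pyridine oxidises both primary alcohols, and the route is rejoined at dialdehyde 15.

Further compounds
F1 | step 9 | 1-{(Z)-2-[(benzoyloxy)methyl]-3-[(4R,5S)-5-formyl-2,2-dimethyl-1,3-dioxolan-4-yl]prop-2-en-1-yl}tetrahydrothiophenium bromide | O=C(OC/C(C[S+]1CCCC1)=C/[C@H]1OC(C)(C)O[C@@H]1C=O)c1ccccc1.[Br-]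
F2 | step 9 | [5,6-epoxy-3,4-(isopropylidenedioxy)cyclohex-1-en-1-yl]methyl benzoate, epoxide oxygen cis to O4 and trans to O3 | O=C(OCC1=C[C@H]2OC(C)(C)O[C@@H]2[C@@H]3O[C@H]13)c1ccccc1
F3 | step 10 | (3R,4R,5R,6S)-1-(hydroxymethyl)-3,4-(isopropylidenedioxy)cyclohex-1-ene-5,6-diol | OCC1=C[C@H]2OC(C)(C)O[C@@H]2[C@H](O)[C@H]1O
F4 | step 10 | 3,4:6,7-di-O-isopropylidene derivative of the C7-debenzoylated pentaol, O5 free | CC1(C)OCC2=C[C@H]3OC(C)(C)O[C@@H]3[C@H](O)[C@H]2O1
F5 | step 10 | 5-O-benzoyl-3,4:6,7-di-O-isopropylidene derivative | CC1(C)OCC2=C[C@H]3OC(C)(C)O[C@@H]3[C@H](OC(=O)c3ccccc3)[C@H]2O1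
F6 | step 10 | (3R,4S,5R,6S)-5-(benzoyloxy)-1-(hydroxymethyl)cyclohex-1-ene-3,4,6-triol | OCC1=C[C@@H](O)[C@H](O)[C@H](OC(=O)c2ccccc2)[C@H]1O
F7 | step 8 | (E)-2-[(benzoyloxy)methyl]-3-[(4R,5R)-5-(hydroxymethyl)-2,2-dimethyl-1,3-dioxolan-4-yl]prop-2-en-1-yl 4-oxopentanoate | O=C(OC/C(COC(=O)CCC(C)=O)=C/[C@H]1OC(C)(C)O[C@@H]1CO)c1ccccc1
F8 | step 8 | (E)-2-(hydroxymethyl)-3-[(4R,5R)-5-(hydroxymethyl)-2,2-dimethyl-1,3-dioxolan-4-yl]prop-2-en-1-yl benzoate | O=C(OC/C(CO)=C/[C@H]1OC(C)(C)O[C@@H]1CO)c1ccccc1
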